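**Plan**

- Retrosynthesis: the C4–C5 epoxide is taken back to the 4Z alkene, and the O8 and O9 esters and C11=C13 are removed. The ten-membered ring is cut at C1=C10 (metathesis), then C3–C4 (Negishi), C4=C5 (iodo-olefination) and C9–C10 (aldol). C5 and C9 are rejoined as a cyclopentene, and the O6–C12 lactone bond is cut last.
- Enabling feature (germacrane numbering): O6, C11 (on C7) and O8 lie on one face of C6–C7–C8. With C5 bonded to C9 these atoms sit on an all-cis cyclopentene (C5–C9) that keeps a mirror plane through C7 as long as the lactone ring O6–C6–C7–C11–C12 is open.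
- Forward: the γ-lactone ring closes first by enzymatic desymmetrisation. Ozone then opens the carbocycle, with C5 resting as a lactol on O8. C9 is extended by aldol, C5 by olefination and coupling, and the ten-membered ring closes at C1=C10. C13, the two esters and the epoxide follow.
- Stereochemistry: C6, C7, C8 from the meso ring and the lipase; C9 from Cram-chelate aldol addition; 4Z from Stork–Zhao/Negishi; 1(10)E from the ring; C4 and C5 from peracid attack on the outer face of the macrocyclic alkene.

Key step: step 5

Remark: germacrane numbering is used for every intermediate; the lipase is assumed to lactonise onto the (S)-configured carbinol of 7 (C6), a sense that only screening can confirm.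

**Route**

Step 1
Reactants: 1 furfural; 2 methyl bromoacetate
Product: 3 methyl 3-(furan-2-yl)-3-hydroxypropanoate (racemic)
Conditions: Zn dust (Me3SiCl-activated), THF, 40 °C; aq NH4Cl
Reagents that add atoms: none
Why: Reformatsky reaction, in which the bromozinc enolate of 2 adds to the aldehyde without touching the furan or the ester.

Step 2
Reactants: 3 methyl 3-(furan-2-yl)-3-hydroxypropanoate
Product: 4 methyl 2-(trans-2-hydroxy-5-oxocyclopent-3-en-1-yl)acetate (racemic)
Conditions: ZnCl2, 1,4-dioxane/H2O 1:1, pH 6, 70 °C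
Reagents that add atoms: water, O
Why: Piancatelli rearrangement, in which ionisation of the furylcarbinol, addition of water at C5 of the furan, ring opening and conrotatory 4π electrocyclisation give the 4-hydroxycyclopentenone with the side chain trans to the hydroxyl (a relationship that step 3 erases).

Step 3
Reactants: 4 methyl 2-(trans-2-hydroxy-5-oxocyclopent-3-en-1-yl)acetate
Product: 5 methyl 2-(2,5-dioxocyclopent-3-en-1-yl)acetate
Conditions: MnO2 (activated), CH2Cl2, rt; filtration
Reagents that add atoms: none
Why: MnO2 oxidises the allylic alcohol under neutral conditions, so the CH-acidic ene-dione should be obtained by filtration alone without basic work-up.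

Step 4
Reactants: 5 methyl 2-(2,5-dioxocyclopent-3-en-1-yl)acetate
Product: 7 methyl 2-[(2R,5S)-2,5-dihydroxycyclopent-3-en-1-yl]acetate (meso all-cis diol ester), via cis-hydroxy enone 6 (not isolated)
Conditions: NaBH4, CeCl3·7H2O, MeOH, −78 °C; pH 7 phosphate buffer at −78 °C; no acid or base in work-up
Reagents that add atoms: none
Why: Luche reduction, in which hydride adds to each carbonyl from the face opposite the side chain on C7 so that both hydroxyls end cis to it and the diol is meso, while CeCl3 keeps the medium non-basic so that carbonyl addition should outrun enolisation of the acidic dione and the product should not lactonise.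

Step 5
Reactants: 7 methyl 2-[(2R,5S)-2,5-dihydroxycyclopent-3-en-1-yl]acetate
Product: 8 (3aR,4R,6aS)-4-hydroxy-3,3a,4,6a-tetrahydro-2H-cyclopenta[b]furan-2-one
Conditions: Novozym 435 (immobilised Candida antarctica lipase B), 4 Å molecular sieves, MTBE, 30 °C; enzyme filtered off, filtrate used directly
Reagents that add atoms: none
Why: The active-site serine is acylated by the methyl ester of 7 (methanol leaves and is held by the sieves), and in the chiral pocket only one of the two enantiotopic hydroxyls, the (S)-carbinol at C6, is expected to reach the acyl-enzyme carbonyl, so the O6–C12 bond forms and the enzyme is released. The closest known reactions are lipase-catalysed lactonisations of γ-hydroxy esters and lipase desymmetrisations of meso cyclopent-4-ene-1,3-diols. The γ-lactone closes in a 5-exo-trig mode onto a hydroxyl that is cis to the side chain, so only the cis-fused bicycle can arise. The relative configuration of C6, C7 and C8 is already fixed by the all-cis ring of 7, and their absolute configuration (3aR,4R,6aS) follows solely from which hydroxyl the enzyme selects. The step needs enantiotopic-group selection without uncatalysed ring closure, and the product must not suffer acyl transfer from O6 to O8, which would interconvert 8 and its mirror image; the neutral aprotic medium, the mild temperature and the absence of soluble acid or base should secure both, and 8 goes into step 6 without exposure to base.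

Step 6
Reactants: 8 (3aR,4R,6aS)-4-hydroxy-3,3a,4,6a-tetrahydro-2H-cyclopenta[b]furan-2-one
Product: 10 6-hydroxy-2-oxohexahydrofuro[3,4-b]furan-4-carbaldehyde (C5 lactol on O8; C9 aldehyde free), via hydroxy dialdehyde 9 (not isolated)
Conditions: O3, CH2Cl2, −78 °C; PPh3, −78 °C → rt
Reagents that add atoms: ozone, [O-][O+]=O
Why: Ozonolysis with reductive work-up cleaves the only alkene, and the free O8 hydroxyl closes on the C5 aldehyde to a five-membered lactol (it cannot reach C9), which leaves C9 as the only free aldehyde.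

Step 7
Reactants: 11 methyl 2-bromopropanoate; 12 diphenyl diselenide
Product: 13 methyl 2-(phenylselanyl)propanoate (racemic)
Conditions: 12, NaBH4, EtOH, 0 °C; then 11, 0 °C → rt
Reagents that add atoms: none
Why: SN2 displacement of the α-bromide by sodium benzeneselenolate (NaSePh) made in the flask from the diselenide.

Step 8
Reactants: 13 methyl 2-(phenylselanyl)propanoate
Product: 14 1-methoxy-2-(phenylselanyl)-1-(trimethylsilyloxy)prop-1-ene (E/Z mixture)
Conditions: LiN(iPr)2, THF, −78 °C; Me3SiCl
Reagents that add atoms: chlorotrimethylsilane, C[Si](C)(C)Cl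
Why: Kinetic ester enolisation and O-silylation, the α-selanyl enolate having no β-leaving group and being stable at −78 °C.

Step 9
Reactants: 10 lactol aldehyde; 14 ketene silyl acetal
Product: 15 methyl 3-hydroxy-3-(6-hydroxy-2-oxohexahydrofuro[3,4-b]furan-4-yl)-2-methyl-2-(phenylselanyl)propanoate (8,9-syn; C10 epimers)
Conditions: MgBr2·OEt2 (3 equiv), 14 (2.5 equiv), CH2Cl2, −78 → −30 °C; aq citric acid
Reagents that add atoms: none
Why: Mukaiyama aldol under Cram-chelate control, in which MgBr2 bridges the aldehyde oxygen and the lactol ring oxygen O8 and the ketene acetal attacks from the side of H8, setting C9 syn to O8 as in the target, while the lactol hydroxyl is silylated in passing and freed on work-up and the C10 epimers converge in step 13.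

Step 10
Reactants: 15 aldol adduct
Product: 17 9-O-tert-butyldimethylsilyl ether of 15 with free lactol hydroxyl, via bis-silyl ether 16 (not isolated)
Conditions: TBSOTf, 2,6-lutidine, CH2Cl2, −78 → 0 °C; then AcOH/THF/H2O 3:1:1, rt
Reagents that add atoms: tert-butyldimethylsilyl trifluoromethanesulfonate, CC(C)(C)[Si](C)(C)OS(=O)(=O)C(F)(F)F
Why: Both hydroxyls are silylated, and the anomeric silyl acetal, far more acid-labile than the secondary silyl ether, should then hydrolyse selectively.

Step 11
Reactants: 17 9-O-silyl lactol; 18 ethyltriphenylphosphonium iodide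
Product: 20 (Z)-iodoalkene with O8 triethylsilyl ether, via hydroxy iodoalkene 19 (not isolated)
Conditions: 18, n-BuLi, THF, rt; I2, −78 °C; NaN(SiMe3)2, −78 °C; sodium salt of 17 (NaN(SiMe3)2, THF, −78 °C), −78 → −30 °C; Et3SiCl, −78 °C
Reagents that add atoms: iodine, II; chlorotriethylsilane, CC[Si](CC)(CC)Cl
Why: Stork–Zhao olefination of the lactol, in which the lactolate opens to the C5 aldehyde, the α-iodo ylide gives the (Z)-iodoalkene with iodine cis to C6, and the O8 alkoxide is silylated in the cold before it can attack C12 or C14 or take the silyl group from O9.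

Step 12
Reactants: 20 (Z)-iodoalkene; 21 but-3-enylzinc bromide (CH2=CHCH2CH2ZnBr)
Product: 22 (Z)-diene selenide (C4 now carries C3–C2–C1=CH2)
Conditions: PdCl2(dppf) (5 mol %), THF/DMF, rt
Reagents that add atoms: none
Why: Negishi coupling with retention of olefin geometry puts C3 cis to C6, and oxidative addition into the C–I bond is much faster than ionisation of the hindered allylic lactone.

Step 13
Reactants: 22 (Z)-diene selenide
Product: 24 acrylate triene (C10=CH2), via selenoxide 23 (not isolated)
Conditions: NaIO4, NaHCO3, THF/MeOH/H2O, 0 °C → rt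
Reagents that add atoms: none
Why: Selenide oxidation and selenoxide syn-elimination, which runs toward the methyl group and not toward the oxygen-bearing C9, unmask the acrylate and remove the C10 stereocentre.

Step 14
Reactants: 24 acrylate triene
Product: 25 ten-membered (1(10)E,4Z)-diene lactone with O8 triethylsilyl and O9 tert-butyldimethylsilyl ethers
Conditions: second-generation Hoveyda–Grubbs catalyst (H2IMes)Cl2Ru=CH(2-iPrO-C6H4) (10 mol %), 1,4-benzoquinone, toluene (1 mM), 80 °C
Reagents that add atoms: none
Why: Ring-closing metathesis, in which the catalyst loads at the monosubstituted C1 olefin and closes onto the 1,1-disubstituted acrylate with loss of ethene, the ten-membered ring allows only the isomer with C2 and C9 cis, and the conjugated trisubstituted product should not react further.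

Step 15
Reactants: 25 ten-membered diene lactone
Product: 29 11(13)-methylene lactone, via silyl ketene acetal 26 (not isolated), via Mannich base 27 (not isolated), via ammonium iodide 28 (not isolated)
Conditions: LiN(SiMe3)2, Me3SiCl (in situ), THF, −78 °C; CH2=NMe2+ I−, CH2Cl2, rt; MeI, MeOH, rt; aq NaHCO3, CH2Cl2
Reagents that add atoms: N,N-dimethylmethyleneiminium iodide, C=[N+](C)C.[I-]
Why: Mannich methylenation, in which the lactone is the only readily enolised carbonyl, its enolate is trapped at once as the silyl ketene acetal so that it cannot add across the ring to the enoate, the iminium salt alkylates C11, and quaternisation followed by E1cB loss of trimethylamine gives the exocyclic alkene.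

Step 16
Reactants: 29 11(13)-methylene lactone
Product: 30 C8 alcohol (O9 silyl ether kept)
Conditions: HF·pyridine, pyridine, THF, 0 °C
Reagents that add atoms: none
Why: The less hindered triethylsilyl ether should be cleaved by buffered HF·pyridine well before the tert-butyldimethylsilyl ether, and the weakly acidic medium should not move the lactone from O6 to O8.

Step 17
Reactants: 30 C8 alcohol
Product: 31 C8 methacrylate
Conditions: methacrylic anhydride, Et3N, DMAP (cat.), CH2Cl2, 0 °C → rt
Reagents that add atoms: methacrylic anhydride, C=C(C)C(=O)OC(=O)C(C)=C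
Why: DMAP-catalysed acylation of the free C8 hydroxyl, the amine bases being too weak to form the alkoxide that could attack C12 or C14.

Step 18
Reactants: 31 C8 methacrylate
Product: 32 C9 alcohol
Conditions: HF·pyridine, THF, 0 °C → rt
Reagents that add atoms: none
Why: Fluoride cleavage of the remaining silyl ether under acidic conditions, where the hindered methacrylate is not expected to migrate from O8 to the freed O9 hydroxyl.

Step 19
Reactants: 32 C9 alcohol
Product: 33 C9 acetate (4Z alkene)
Conditions: Ac2O, pyridine, DMAP (cat.), CH2Cl2, 0 °C, on the crude alcohol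
Reagents that add atoms: acetic anhydride, CC(=O)OC(C)=O
Why: Fast DMAP-catalysed acetylation of the allylic C9 hydroxyl, run at once to forestall acyl migration between O8 and O9.

Step 20
Reactants: 33 C9 acetate
Product: 34 methyl (1(10)E,4R,5S,6R,7R,8S,9S)-9-acetoxy-4,5-epoxy-8-(2-methylprop-2-enoyloxy)germacra-1(10),11(13)-dien-12,6-olid-14-oate (target)
Conditions: mCPBA, NaHCO3, CH2Cl2, 0 °C
Reagents that add atoms: 3-chloroperoxybenzoic acid, OOC(=O)c1cccc(Cl)c1
Why: Prilezhaev epoxidation, in which the trisubstituted C4=C5 alkene is the only electron-rich double bond and, with H6 held in the olefin plane by allylic 1,3-strain, the peracid should reach the outer face on the side of O6 and away from C7, which gives the (4R,5S)-epoxide.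

**Compound list**

1 | furfural | O=Cc1ccco1 | starting material
2 | methyl bromoacetate | COC(=O)CBr | starting material
3 | methyl 3-(furan-2-yl)-3-hydroxypropanoate (racemic) | COC(=O)CC(O)c1ccco1 | intermediate
4 | methyl 2-(trans-2-hydroxy-5-oxocyclopent-3-en-1-yl)acetate (racemic, one enantiomer drawn) | COC(=O)C[C@@H]1[C@@H](O)C=CC1=O | intermediate
5 | methyl 2-(2,5-dioxocyclopent-3-en-1-yl)acetate | COC(=O)CC1C(=O)C=CC1=O | intermediate
6 | methyl 2-(cis-2-hydroxy-5-oxocyclopent-3-en-1-yl)acetate (racemic, one enantiomer drawn) | COC(=O)C[C@H]1[C@@H](O)C=CC1=O | intermediate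
7 | methyl 2-[(2R,5S)-2,5-dihydroxycyclopent-3-en-1-yl]acetate (meso; both hydroxyls cis to the side chain) | COC(=O)C[C@H]1[C@@H](O)C=C[C@H]1O | intermediate
8 | (3aR,4R,6aS)-4-hydroxy-3,3a,4,6a-tetrahydro-2H-cyclopenta[b]furan-2-one | O=C1C[C@@H]2[C@H](O)C=C[C@@H]2O1 | intermediate
9 | 3-(1-hydroxy-2-oxoethyl)-5-oxotetrahydrofuran-2-carbaldehyde (C5 and C9 aldehydes open; C6, C7, C8 as in 8) | O[C@H](C=O)[C@H]1CC(=O)O[C@H]1C=O | intermediate
10 | 6-hydroxy-2-oxohexahydrofuro[3,4-b]furan-4-carbaldehyde (C5 lactol closed on O8, anomers; C9 aldehyde free; C6, C7, C8 as in 8) | O=C[C@H]1OC(O)[C@@H]2OC(=O)C[C@H]12 | intermediate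
11 | methyl 2-bromopropanoate (racemic) | CC(Br)C(=O)OC | starting material
12 | diphenyl diselenide | c1ccc(cc1)[Se][Se]c1ccccc1 | starting material
13 | methyl 2-(phenylselanyl)propanoate (racemic) | COC(=O)C(C)[Se]c1ccccc1 | intermediate
14 | 1-methoxy-2-(phenylselanyl)-1-(trimethylsilyloxy)prop-1-ene (E/Z mixture) | COC(O[Si](C)(C)C)=C(C)[Se]c1ccccc1 | intermediate
15 | methyl 3-hydroxy-3-(6-hydroxy-2-oxohexahydrofuro[3,4-b]furan-4-yl)-2-methyl-2-(phenylselanyl)propanoate (O8 and O9 syn; C10 and anomeric carbon as mixtures) | COC(=O)C(C)([Se]c1ccccc1)[C@H](O)[C@H]1OC(O)[C@@H]2OC(=O)C[C@H]12 | intermediate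
16 | bis(tert-butyldimethylsilyl) ether of 15 (on O9 and on the anomeric oxygen) | COC(=O)C(C)([Se]c1ccccc1)[C@H](O[Si](C)(C)C(C)(C)C)[C@H]1OC(O[Si](C)(C)C(C)(C)C)[C@@H]2OC(=O)C[C@H]12 | intermediate
17 | 9-O-tert-butyldimethylsilyl ether of 15 (anomeric hydroxyl free) | COC(=O)C(C)([Se]c1ccccc1)[C@H](O[Si](C)(C)C(C)(C)C)[C@H]1OC(O)[C@@H]2OC(=O)C[C@H]12 | intermediate
18 | ethyltriphenylphosphonium iodide | CC[P+](c1ccccc1)(c1ccccc1)c1ccccc1.[I-] | starting material
19 | γ-lactone (C12 on O6) with a (Z)-2-iodoprop-1-enyl group on C6 and the chain C8H(OH)–C9H(OTBS)–C10(CH3)(SePh)CO2CH3 on C7 (formed as the sodium alkoxide) | COC(=O)C(C)([Se]c1ccccc1)[C@H](O[Si](C)(C)C(C)(C)C)[C@@H](O)[C@H]1CC(=O)O[C@H]1/C=C(/C)I | intermediate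
20 | O8 triethylsilyl ether of 19 | COC(=O)C(C)([Se]c1ccccc1)[C@H](O[Si](C)(C)C(C)(C)C)[C@@H](O[Si](CC)(CC)CC)[C@H]1CC(=O)O[C@H]1/C=C(/C)I | intermediate
21 | but-3-en-1-ylzinc bromide | C=CCC[Zn]Br | starting material
22 | as 20 with the iodine replaced by but-3-enyl: (Z)-2-methylhexa-1,5-dienyl group on C6 | COC(=O)C(C)([Se]c1ccccc1)[C@H](O[Si](C)(C)C(C)(C)C)[C@@H](O[Si](CC)(CC)CC)[C@H]1CC(=O)O[C@H]1/C=C(/C)CCC=C | intermediate
23 | selenoxide of 22 | COC(=O)C(C)([Se](=O)c1ccccc1)[C@H](O[Si](C)(C)C(C)(C)C)[C@@H](O[Si](CC)(CC)CC)[C@H]1CC(=O)O[C@H]1/C=C(/C)CCC=C | intermediate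
24 | acrylate triene: methyl 2-methylidene ester with C9H(OTBS)–C8H(OSiEt3) leading to the lactone that bears the (Z)-2-methylhexa-1,5-dienyl group | C=C(C(=O)OC)[C@H](O[Si](C)(C)C(C)(C)C)[C@@H](O[Si](CC)(CC)CC)[C@H]1CC(=O)O[C@H]1/C=C(/C)CCC=C | intermediate
25 | methyl (1(10)E,4Z)-9-(tert-butyldimethylsilyloxy)-8-(triethylsilyloxy)germacra-1(10),4-dien-12,6-olid-14-oate (C6–C9 as in 34) | CC[Si](CC)(CC)O[C@H]1[C@H]2CC(=O)O[C@H]2/C=C(/C)CC/C=C(/C(=O)OC)[C@@H]1O[Si](C)(C)C(C)(C)C | intermediate
26 | trimethylsilyl ketene acetal of lactone 25 (C11=C12–OSiMe3) | CC[Si](CC)(CC)O[C@H]1[C@H]2C=C(O[Si](C)(C)C)O[C@H]2/C=C(/C)CC/C=C(/C(=O)OC)[C@@H]1O[Si](C)(C)C(C)(C)C | intermediate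
27 | 11-(dimethylaminomethyl) derivative of 25 (C11 epimers) | CC[Si](CC)(CC)O[C@H]1[C@H]2C(CN(C)C)C(=O)O[C@H]2/C=C(/C)CC/C=C(/C(=O)OC)[C@@H]1O[Si](C)(C)C(C)(C)C | intermediate
28 | trimethylammonium iodide from 27 | CC[Si](CC)(CC)O[C@H]1[C@H]2C(C[N+](C)(C)C)C(=O)O[C@H]2/C=C(/C)CC/C=C(/C(=O)OC)[C@@H]1O[Si](C)(C)C(C)(C)C.[I-] | intermediate
29 | methyl (1(10)E,4Z)-9-(tert-butyldimethylsilyloxy)-8-(triethylsilyloxy)germacra-1(10),4,11(13)-trien-12,6-olid-14-oate | CC[Si](CC)(CC)O[C@H]1[C@H]2C(=C)C(=O)O[C@H]2/C=C(/C)CC/C=C(/C(=O)OC)[C@@H]1O[Si](C)(C)C(C)(C)C | intermediate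
30 | 8-hydroxy compound from 29 (O9 silyl ether kept) | O[C@H]1[C@H]2C(=C)C(=O)O[C@H]2/C=C(/C)CC/C=C(/C(=O)OC)[C@@H]1O[Si](C)(C)C(C)(C)C | intermediate
31 | 8-O-methacrylate of 30 | C=C(C)C(=O)O[C@H]1[C@H]2C(=C)C(=O)O[C@H]2/C=C(/C)CC/C=C(/C(=O)OC)[C@@H]1O[Si](C)(C)C(C)(C)C | intermediate
32 | 9-hydroxy 8-O-methacrylate | C=C(C)C(=O)O[C@H]1[C@H]2C(=C)C(=O)O[C@H]2/C=C(/C)CC/C=C(/C(=O)OC)[C@@H]1O | intermediate
33 | methyl (1(10)E,4Z)-9-acetoxy-8-(2-methylprop-2-enoyloxy)germacra-1(10),4,11(13)-trien-12,6-olid-14-oate | C=C(C)C(=O)O[C@H]1[C@H]2C(=C)C(=O)O[C@H]2/C=C(/C)CC/C=C(/C(=O)OC)[C@@H]1OC(C)=O | intermediate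
34 | methyl (1(10)E,4R,5S,6R,7R,8S,9S)-9-acetoxy-4,5-epoxy-8-(2-methylprop-2-enoyloxy)germacra-1(10),11(13)-dien-12,6-olid-14-oate | C=C(C)C(=O)O[C@H]1[C@H]2C(=C)C(=O)O[C@H]2[C@@H]2O[C@]2(C)CC/C=C(/C(=O)OC)[C@@H]1OC(C)=O | target

**Count and risks**

Total: 20 steps. Longest linear sequence: 18 steps (steps 1–6 and 9–20; steps 7 and 8 prepare reagent 14).

Steps most likely to fail:

1. Step 14. Intermolecular metathesis at the monosubstituted olefin (dimers, oligomers) may outrun closure onto the hindered, electron-poor 1,1-disubstituted olefin, and ring strain may hold back the ten-membered ring. The fallback closes the ring by irreversible C–C coupling at C3–C4 instead of at C1=C10. Setting out from 20, NaIO4 oxidation and selenoxide elimination would give the iodo acrylate F1. Cross-metathesis with an excess of 2-(but-3-en-1-yl)-4,4,5,5-tetramethyl-1,3,2-dioxaborolane (second-generation Grubbs catalyst (H2IMes)(PCy3)Cl2Ru=CHPh, CH2Cl2, 40 °C) would give the (E)-configured alkylboronate F2. An intramolecular sp3–sp2 Suzuki–Miyaura coupling (Pd(OAc)2, RuPhos, K3PO4, toluene/H2O, high dilution, 60 °C) would then join C3 to C4 and return to 25.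

2. Step 11. The O8 alkoxide released on lactol opening may attack the lactone carbonyl C12 or the ester carbonyl C14 (acyl transfer, lactonisation), or take the silyl group from O9 before it is capped; the lactol may also open too slowly at the low temperature needed to prevent this. The fallback forms no alkoxide. From 17, NaBH4 in buffered ethanol (pH 7, 0 °C) would reduce the lactol to the diol F3. Et3SiOTf and 2,6-lutidine would give the bis(triethylsilyl) ether F4. Swern conditions ((COCl)2, DMSO, CH2Cl2, −78 → −30 °C; Et3N) would cleave and oxidise only the primary silyl ether to the aldehyde F5. Stork–Zhao olefination of this aldehyde, as in step 11 but without base for a hydroxyl, would give 20.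

3. Step 5. The enzyme may acylate the wrong enantiotopic hydroxyl or discriminate poorly, uncatalysed ring closure of 7 may add racemic lactone, and acyl transfer between O6 and O8 may erode the enantiomeric purity. The fallback selects by intermolecular acylation. From 7, lipase-catalysed acetylation with vinyl acetate (Pseudomonas cepacia lipase or Candida antarctica lipase B, MTBE, rt) would give the monoacetate F6; this is a standard desymmetrisation of meso cyclopent-4-ene-1,3-diols and should follow the empirical rule for secondary alcohols, acylating the (R)-carbinol C8. PPTS in toluene (50 °C) would close the lactone on the remaining C6 hydroxyl to the acetoxy lactone F7. Lipase-catalysed butanolysis of the acetate (Candida antarctica lipase B, n-BuOH, MTBE) would return to 8.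

Further compounds

F1 | step 14 | iodo acrylate: compound 20 after selenoxide elimination (C10=CH2; (Z)-iodoalkene kept) | C=C(C(=O)OC)[C@H](O[Si](C)(C)C(C)(C)C)[C@@H](O[Si](CC)(CC)CC)[C@H]1CC(=O)O[C@H]1/C=C(/C)I
F2 | step 14 | (E)-enoate with C1=C10 formed and a pinacolboronate on C3; (Z)-iodoalkene kept | CC1(C)OB(OC1(C)C)CC/C=C(/C(=O)OC)[C@H](O[Si](C)(C)C(C)(C)C)[C@@H](O[Si](CC)(CC)CC)[C@H]1CC(=O)O[C@H]1/C=C(/C)I
F3 | step 11 | diol from reduction of lactol 17 (C5 primary hydroxyl, C8 secondary hydroxyl) | COC(=O)C(C)([Se]c1ccccc1)[C@H](O[Si](C)(C)C(C)(C)C)[C@@H](O)[C@H]1CC(=O)O[C@H]1CO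
F4 | step 11 | bis(triethylsilyl) ether of F3 | COC(=O)C(C)([Se]c1ccccc1)[C@H](O[Si](C)(C)C(C)(C)C)[C@@H](O[Si](CC)(CC)CC)[C@H]1CC(=O)O[C@H]1CO[Si](CC)(CC)CC
F5 | step 11 | C5 aldehyde with O8 triethylsilyl and O9 tert-butyldimethylsilyl ethers | COC(=O)C(C)([Se]c1ccccc1)[C@H](O[Si](C)(C)C(C)(C)C)[C@@H](O[Si](CC)(CC)CC)[C@H]1CC(=O)O[C@H]1C=O
F6 | step 5 | monoacetate of 7 (acetate on the (R)-carbinol C8; C6 hydroxyl free) | COC(=O)C[C@@H]1[C@H](OC(C)=O)C=C[C@@H]1O
F7 | step 5 | O-acetate of 8 | O=C1C[C@@H]2[C@H](OC(C)=O)C=C[C@@H]2O1
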